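Ring B (b1 C–OAr, b2 C–OH, b3 CH, b4 C–OH, b5 CH, b6 C–chain) has para oxygens at b1 and b4, a third oxygen at b2 and the alkyl tether at b6. This is the imprint of a semisquarate joined to a 1-alken-2-yl group. Everything rests on cutting b4–b5. Heating a 4-alkenyl-4-silyloxy-3-isopropoxycyclobutenone, which already carries the fourteen-methylene tether and ring A, turns the four-membered ring into aromatic ring B in one operation. It leaves b1–O silylated, b2–O isopropylated and b4–O free. That differentiation permits meta C–H borylation of ring A and copper-mediated b1–O–aryl closure of the twenty-membered macrocycle.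

Key step: step 5

Remarks on the chemistry:
- The target has no stereocentre. The only sp3 centre that matters on the way (the cyclobutenone carbinol carbon) is racemic and disappears on aromatisation.
- Ring A is labelled a1 (C–O), a2, a3 (C–chain), a4, a5 (C–O–b1), a6.
- The silyl group is tert-butyldimethylsilyl. The derived aryl silyl ether at b1 must outlast heating next to a free phenol, a phenoxide alkylation and chromatography. A smaller trialkylsilyl group on a phenolic oxygen could be lost or handed over under base, which would erase the b1/b4 distinction.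
- Ring A stays free of halogen and boron until the organolithium chemistry is over.
- 3-Methoxybenzyl chloride, 1,12-dibromododecane, 2,3-dibromopropene and diisopropyl squarate are assumed to be catalogue items.

Step 1
Reactants: 1 3-methoxybenzyl chloride; 2 1,12-dibromododecane
Product: 4 1-(13-bromotridecyl)-3-methoxybenzene, via 3-methoxybenzylmagnesium chloride 3 (not isolated)
Conditions: Mg, 2-MeTHF, 0 °C; then added slowly to 2 (3 equiv), Li2CuCl4 (3 mol %), THF, −10 °C → rt
Reagents that add atoms: none
Why: Copper-catalysed Grignard–alkyl bromide cross-coupling (Kochi type) joins the two sp3 carbons, and slow addition of the Grignard reagent to a threefold excess of the symmetrical dibromide keeps double substitution low while unreacted 2 is recovered by chromatography.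

Step 2
Reactants: 4 1-(13-bromotridecyl)-3-methoxybenzene; 5 2,3-dibromoprop-1-ene
Product: 7 1-(15-bromohexadec-15-en-1-yl)-3-methoxybenzene, via 13-(3-methoxyphenyl)tridecylmagnesium bromide 6 (not isolated)
Conditions: Mg, THF, 45 °C; then 5 (1.3 equiv), CuBr·SMe2 (5 mol %), 0 °C → rt
Reagents that add atoms: none
Why: In this allylic substitution of a Grignard reagent on 2,3-dibromopropene, direct and transposed attack give the same 2-bromo-1-alkene and the vinylic C–Br bond is inert, so the fourteen-methylene chain and the bromoalkene arrive together without any alkyne hydrobromination.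

Step 3
Reactants: 8 diisopropyl squarate
Product: 10 3-isopropoxycyclobut-3-ene-1,2-dione, via 4-hydroxy-2,3-diisopropoxycyclobut-2-en-1-one 9 (not isolated)
Conditions: LiAlH(Ot-Bu)3 (1.05 equiv), THF, −78 → 0 °C; aq HCl quench; crude 9, conc. HCl (cat.), CH2Cl2, rt
Reagents that add atoms: none
Why: The bulky hydride performs a single 1,2-reduction of one of the two equivalent carbonyl groups, and acid then ionises the allylic carbinol and hydrolyses the alkoxy-stabilised cation with loss of isopropanol, which is the standard squarate-to-cyclobutenedione transposition.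

Step 4
Reactants: 7 1-(15-bromohexadec-15-en-1-yl)-3-methoxybenzene; 10 3-isopropoxycyclobut-3-ene-1,2-dione
Product: 13 4-(tert-butyldimethylsilyloxy)-3-isopropoxy-4-[16-(3-methoxyphenyl)hexadec-1-en-2-yl]cyclobut-2-en-1-one (racemic), via alkenyllithium 11 (not isolated), via lithium alkoxide 12 (not isolated)
Conditions: t-BuLi (2.0 equiv), Et2O, −78 °C; cannula into 10 (1.2 equiv), THF, −78 °C; TBSOTf (1.5 equiv), −78 → 0 °C
Reagents that add atoms: tert-butyldimethylsilyl trifluoromethanesulfonate, CC(C)(C)[Si](C)(C)OS(=O)(=O)C(F)(F)F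
Why: Bromine–lithium exchange is followed by 1,2-addition to the carbonyl flanked by the isopropoxy-bearing carbon, which is ketone-like whereas the other carbonyl is a deactivated vinylogous ester, and the hindered alkoxide is captured by the silyl triflate; the new quaternary centre forms as a racemate and is erased in step 5.

Step 5
Reactants: 13 4-(tert-butyldimethylsilyloxy)-3-isopropoxy-4-[16-(3-methoxyphenyl)hexadec-1-en-2-yl]cyclobut-2-en-1-one
Product: 16 4-(tert-butyldimethylsilyloxy)-3-isopropoxy-5-[14-(3-methoxyphenyl)tetradecyl]phenol, via dienylketene 14 (not isolated), via cyclohexadienone 15 (not isolated)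
Conditions: PhMe (0.02 M, degassed), 110 °C, Ar
Reagents that add atoms: none
Why: Heat opens the C1–C4 bond of 13 in a conrotatory four-electron electrocyclic reaction in which the donor silyloxy group turns outward and the alkenyl group inward, giving the Z-configured dienylketene 14. A disrotatory six-electron electrocyclisation then bonds the ketene carbon (future b4) to the methylene terminus (future b5), closing the only new ring, a six-membered all-carbon one, and the resulting cyclohexadienone 15 enolises irreversibly to arene 16. The closest known reaction type is the Moore ring expansion of squarate-derived 4-alkenyl-4-oxycyclobutenones to hydroquinone derivatives, used here within its usual substrate class. No stereocentre is formed, and the racemic quaternary carbon of 13 becomes planar b1. The selectivity required is positional and rests on the substrate: the carbinol oxygen ends at b1 still silylated, the neighbouring isopropoxy carbon becomes b2, the ketene oxygen becomes the free b4 hydroxyl and the chain-bearing alkene carbon becomes b6, while the outward preference of oxygen ensures that the alkene, not the silyloxy group, faces the ketene. The step is a pure isomerisation, and dilute degassed toluene suppresses capture of the ketene by the phenolic product and oxidation of the electron-rich arene.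

Step 6
Reactants: 16 4-(tert-butyldimethylsilyloxy)-3-isopropoxy-5-[14-(3-methoxyphenyl)tetradecyl]phenol
Product: 17 tert-butyl{2-isopropoxy-4-methoxy-6-[14-(3-methoxyphenyl)tetradecyl]phenoxy}dimethylsilane
Conditions: MeI (2 equiv), K2CO3 (2 equiv), dry acetone, rt → 40 °C, Ar
Reagents that add atoms: iodomethane, CI
Why: Williamson O-methylation addresses the only free hydroxyl (b4), and the bulky silyl ether wedged between the isopropoxy group and the alkyl chain should withstand carbonate in dry acetone.

Step 7
Reactants: 17 tert-butyl{2-isopropoxy-4-methoxy-6-[14-(3-methoxyphenyl)tetradecyl]phenoxy}dimethylsilane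
Product: 18 tert-butyl(2-isopropoxy-4-methoxy-6-{14-[3-methoxy-5-(4,4,5,5-tetramethyl-1,3,2-dioxaborolan-2-yl)phenyl]tetradecyl}phenoxy)dimethylsilane
Conditions: [Ir(OMe)(cod)]2 (1.5 mol %), 4,4'-di-tert-butyl-2,2'-bipyridine (3 mol %), B2pin2 (1.0 equiv), THF, 80 °C (sealed)
Reagents that add atoms: bis(pinacolato)diboron, CC1(C)OB(OC1(C)C)B1OC(C)(C)C(C)(C)O1
Why: Iridium-catalysed aromatic C–H borylation is sterically governed, and a5–H is the only aromatic hydrogen without an ortho substituent (a2, b3 and b5 are flanked twice, a4 and a6 once), as is established for 3-alkylanisoles.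

Step 8
Reactants: 18 tert-butyl(2-isopropoxy-4-methoxy-6-{14-[3-methoxy-5-(4,4,5,5-tetramethyl-1,3,2-dioxaborolan-2-yl)phenyl]tetradecyl}phenoxy)dimethylsilane
Product: 19 2-isopropoxy-4-methoxy-6-{14-[3-methoxy-5-(4,4,5,5-tetramethyl-1,3,2-dioxaborolan-2-yl)phenyl]tetradecyl}phenol
Conditions: TBAF (1.1 equiv), AcOH (1.2 equiv), THF, 0 °C, Ar
Reagents that add atoms: none
Why: Fluoride-induced cleavage of an aryl silyl ether is fast even at a hindered phenol, and acetic acid buffering protonates the phenoxide at once and spares the pinacol boronate.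

Step 9
Reactants: 19 2-isopropoxy-4-methoxy-6-{14-[3-methoxy-5-(4,4,5,5-tetramethyl-1,3,2-dioxaborolan-2-yl)phenyl]tetradecyl}phenol
Product: 20 macrocyclic diaryl ether, the a1,b4-di-O-methyl b2-O-isopropyl ether of the target
Conditions: Cu(OAc)2 (2 equiv), B(OH)3 (2 equiv), Et3N (5 equiv), 4 Å MS, MeCN/1,2-dichloroethane, 60 °C, dry air; 19 added by syringe pump (final 2 mM)
Reagents that add atoms: none
Why: In this intramolecular Chan–Lam oxidative C–O coupling the aryl group passes from boron to a divalent copper phenoxide and reductive elimination from trivalent copper forges a5–O–b1; high dilution favours the strain-free twenty-membered ring, boric acid ties up released pinacol, and the phenol cannot couple oxidatively because both ortho positions and the para position are substituted.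

Step 10
Reactants: 20 macrocyclic diaryl ether, the a1,b4-di-O-methyl b2-O-isopropyl ether of the target
Product: 21 target CNP0173380.0
Conditions: BBr3 (8 equiv), CH2Cl2, −78 °C → rt; then MeOH, H2O
Reagents that add atoms: none
Why: Lewis-acid ether cleavage with BBr3 removes the two methyl groups and the isopropyl group by bromide attack at their sp3 carbons, whereas the diaryl ether offers no such carbon and survives.

Compound list
1 | 3-methoxybenzyl chloride | COc1cccc(CCl)c1 | starting material
2 | 1,12-dibromododecane | BrCCCCCCCCCCCCBr | starting material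
3 | 3-methoxybenzylmagnesium chloride | COc1cccc(C[Mg]Cl)c1 | intermediate
4 | 1-(13-bromotridecyl)-3-methoxybenzene | COc1cccc(CCCCCCCCCCCCCBr)c1 | intermediate
5 | 2,3-dibromoprop-1-ene | C=C(Br)CBr | starting material
6 | 13-(3-methoxyphenyl)tridecylmagnesium bromide | COc1cccc(CCCCCCCCCCCCC[Mg]Br)c1 | intermediate
7 | 1-(15-bromohexadec-15-en-1-yl)-3-methoxybenzene | C=C(Br)CCCCCCCCCCCCCCc1cccc(OC)c1 | intermediate
8 | diisopropyl squarate | CC(C)OC1=C(OC(C)C)C(=O)C1=O | starting material
9 | 4-hydroxy-2,3-diisopropoxycyclobut-2-en-1-one (racemic) | CC(C)OC1=C(OC(C)C)C(O)C1=O | intermediate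
10 | 3-isopropoxycyclobut-3-ene-1,2-dione | CC(C)OC1=CC(=O)C1=O | intermediate
11 | [16-(3-methoxyphenyl)hexadec-1-en-2-yl]lithium | [Li]C(=C)CCCCCCCCCCCCCCc1cccc(OC)c1 | intermediate
12 | lithium 2-isopropoxy-1-[16-(3-methoxyphenyl)hexadec-1-en-2-yl]-4-oxocyclobut-2-en-1-olate (racemic) | [Li+].CC(C)OC1=CC(=O)C1([O-])C(=C)CCCCCCCCCCCCCCc1cccc(OC)c1 | intermediate
13 | 4-(tert-butyldimethylsilyloxy)-3-isopropoxy-4-[16-(3-methoxyphenyl)hexadec-1-en-2-yl]cyclobut-2-en-1-one (racemic) | CC(C)OC1=CC(=O)C1(O[Si](C)(C)C(C)(C)C)C(=C)CCCCCCCCCCCCCCc1cccc(OC)c1 | intermediate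
14 | (3Z)-4-(tert-butyldimethylsilyloxy)-3-isopropoxy-19-(3-methoxyphenyl)-5-methylidenenonadeca-1,3-dien-1-one | O=C=C/C(OC(C)C)=C(\C(=C)CCCCCCCCCCCCCCc1cccc(OC)c1)O[Si](C)(C)C(C)(C)C | intermediate
15 | 4-(tert-butyldimethylsilyloxy)-3-isopropoxy-5-[14-(3-methoxyphenyl)tetradecyl]cyclohexa-2,4-dien-1-one | CC(C)OC1=CC(=O)CC(CCCCCCCCCCCCCCc2cccc(OC)c2)=C1O[Si](C)(C)C(C)(C)C | intermediate
16 | 4-(tert-butyldimethylsilyloxy)-3-isopropoxy-5-[14-(3-methoxyphenyl)tetradecyl]phenol | CC(C)Oc1cc(O)cc(CCCCCCCCCCCCCCc2cccc(OC)c2)c1O[Si](C)(C)C(C)(C)C | intermediate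
17 | tert-butyl{2-isopropoxy-4-methoxy-6-[14-(3-methoxyphenyl)tetradecyl]phenoxy}dimethylsilane | CC(C)Oc1cc(OC)cc(CCCCCCCCCCCCCCc2cccc(OC)c2)c1O[Si](C)(C)C(C)(C)C | intermediate
18 | tert-butyl(2-isopropoxy-4-methoxy-6-{14-[3-methoxy-5-(4,4,5,5-tetramethyl-1,3,2-dioxaborolan-2-yl)phenyl]tetradecyl}phenoxy)dimethylsilane | CC(C)Oc1cc(OC)cc(CCCCCCCCCCCCCCc2cc(OC)cc(B3OC(C)(C)C(C)(C)O3)c2)c1O[Si](C)(C)C(C)(C)C | intermediate
19 | 2-isopropoxy-4-methoxy-6-{14-[3-methoxy-5-(4,4,5,5-tetramethyl-1,3,2-dioxaborolan-2-yl)phenyl]tetradecyl}phenol | CC(C)Oc1cc(OC)cc(CCCCCCCCCCCCCCc2cc(OC)cc(B3OC(C)(C)C(C)(C)O3)c2)c1O | intermediate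
20 | macrocyclic diaryl ether with a1 OMe, b2 Oi-Pr, b4 OMe (twenty-membered ring: a3–a4–a5–O–b1–b6 plus fourteen CH2) | COc1cc2cc(c1)Oc1c(OC(C)C)cc(OC)cc1CCCCCCCCCCCCCC2 | intermediate
21 | CNP0173380.0, macrocyclic diaryl ether with a1 OH, b2 OH, b4 OH | Oc1cc2cc(c1)Oc1c(O)cc(O)cc1CCCCCCCCCCCCCC2 | target

Total step count: 10.
Longest linear sequence: 9 steps (1, 2, 4, 5, 6, 7, 8, 9, 10). Step 3 is a one-step side branch.

Steps most likely to fail

Step 9 (macrocyclisation). Transfer of the aryl group from the pinacol boronate to divalent copper is slow, and the b1 hydroxyl is flanked on both sides. Intermolecular O-arylation, protodeboronation and oxidation of the C–B bond may therefore outpace ring closure. The fallback replaces the oxidative coupling by a non-oxidative Ullmann closure. Setting out from 18, copper-catalysed iododeboronation (CuI, 1,10-phenanthroline, KI, MeOH/THF/H2O, air, 60 °C) should give the aryl iodide F1. TBAF/AcOH in THF then frees the iodophenol F2. An Ullmann diaryl ether synthesis under slow addition (CuI, N,N-dimethylglycine, Cs2CO3, dioxane, 100 °C) closes a5–O–b1 and comes back to the route at 20.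

Step 5 (key step). At the temperature of ring opening the silyl group may be lost or handed over between phenolic oxygens. Traces of air may also oxidise the electron-rich product. Either process blurs the b1/b4 distinction. The fallback gives up the silyl label and tells the two oxygens apart by their steric surroundings.
- Setting out from 13, the crude thermolysate is fully desilylated (TBAF, THF, Ar) to the hydroquinone F3.
- F3 is oxidised with Ag2O to the readily purified quinone F4 and reduced back to F3 with Na2S2O4.
- F3 is mono-methylated at the unflanked b4 hydroxyl (MeI 1 equiv, K2CO3, acetone, Ar) to the phenol F5. The b1 hydroxyl is shielded by the isopropoxy group and the chain.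
- Silylation of F5 at b1 (TBSOTf, 2,6-lutidine, CH2Cl2) comes back to the route at 17.

Step 4 (addition and silyl capture). Three events share one flask. Dehydrobromination of 7 may compete with the exchange. The strongly basic alkenyllithium may remove the ring hydrogen of 10 or add in a conjugate sense. Capture of the hindered alkoxide may stay incomplete. The fallback uses a less basic organometallic and a stepwise sequence. Setting out from 7, Mg in THF gives the alkenylmagnesium bromide F6, which is added to 10 at −78 °C in the presence of LaCl3·2LiCl. The carbinol F7 is isolated after an NH4Cl quench. It is silylated separately (TBSOTf, 2,6-lutidine, CH2Cl2, 0 °C) to come back to the route at 13.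

Further compounds
F1 | step 9 | tert-butyl{2-[14-(3-iodo-5-methoxyphenyl)tetradecyl]-6-isopropoxy-4-methoxyphenoxy}dimethylsilane | CC(C)Oc1cc(OC)cc(CCCCCCCCCCCCCCc2cc(I)cc(OC)c2)c1O[Si](C)(C)C(C)(C)C
F2 | step 9 | 2-[14-(3-iodo-5-methoxyphenyl)tetradecyl]-6-isopropoxy-4-methoxyphenol | CC(C)Oc1cc(OC)cc(CCCCCCCCCCCCCCc2cc(I)cc(OC)c2)c1O
F3 | step 5 | 2-isopropoxy-6-[14-(3-methoxyphenyl)tetradecyl]benzene-1,4-diol | CC(C)Oc1cc(O)cc(CCCCCCCCCCCCCCc2cccc(OC)c2)c1O
F4 | step 5 | 2-isopropoxy-6-[14-(3-methoxyphenyl)tetradecyl]cyclohexa-2,5-diene-1,4-dione | CC(C)OC1=CC(=O)C=C(CCCCCCCCCCCCCCc2cccc(OC)c2)C1=O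
F5 | step 5 | 2-isopropoxy-4-methoxy-6-[14-(3-methoxyphenyl)tetradecyl]phenol | CC(C)Oc1cc(OC)cc(CCCCCCCCCCCCCCc2cccc(OC)c2)c1O
F6 | step 4 | [16-(3-methoxyphenyl)hexadec-1-en-2-yl]magnesium bromide | C=C([Mg]Br)CCCCCCCCCCCCCCc1cccc(OC)c1
F7 | step 4 | 4-hydroxy-3-isopropoxy-4-[16-(3-methoxyphenyl)hexadec-1-en-2-yl]cyclobut-2-en-1-one (racemic) | CC(C)OC1=CC(=O)C1(O)C(=C)CCCCCCCCCCCCCCc1cccc(OC)c1
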